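**Retrosynthetic overview**
1. Ring numbering used throughout: C1 = quaternary epoxide carbon bearing CH2OBz, C2 = CHOH, C3 = CHOBz, C4=C5 = alkene, C6 = epoxide CH. Target ⇐ regioselective benzoylation of the epoxy triol ⇐ hydroxyl-directed, anti-selective epoxidation of C1=C6 of a cyclohexa-1,3-dienylmethanol.
2. Enabling feature: the C1–C6 oxirane is an alkene one oxidation level up, so the carbocycle is a masked cyclohexa-1,3-diene. Its two olefinic bonds (C4=C5 and C1=C6) enclose the only unfunctionalised ring atoms (C5, C6), while C1–C4 carry every oxygen.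
3. Key disconnection: both olefinic bonds at once, by a double Wittig annulation of a 1,4-keto aldehyde (C1 ketone, C4 aldehyde) with a C5–C6 vicinal bis-phosphonium salt. The six-membered carbocycle is formed first, the oxirane second.
4. Stereochemistry: the C2/C3 cis-diol is bought as C3/C2 of D-ribono-1,4-lactone, whose ring oxygen marks the future ketone; C1 and C6 are relayed from C2 in the epoxidation.

Key step: step 4

Remark: TBS = tert-butyldimethylsilyl, Bz = benzoyl. The cis-diol diad of the target maps onto C3/C2 of D-ribose, so only C1 and C6 have to be created.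

**Step 1**
Reactants: 1 D-ribono-1,4-lactone; 2 tert-butyldimethylsilyl chloride
Product: 3 (3R,4R,5R)-3,4-bis(TBSO)-5-(TBSO-methyl)oxolan-2-one (2,3,5-tri-O-TBS-D-ribono-1,4-lactone)
Conditions: TBSCl (3.6 equiv), imidazole, DMAP (cat.), DMF, rt → 40 °C
Reagents that add atoms: tert-butyldimethylsilyl chloride, CC(C)(C)[Si](C)(C)Cl
Why: Exhaustive silyl ether formation on the three free hydroxyls leaves only the ring oxygen (the future ketone oxygen) undifferentiated from them, so no selective protection is needed and no stereocentre is touched.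

**Step 2**
Reactants: 3 tri-O-TBS lactone
Product: 4 (2S,3R,4R)-2,3,5-tris(TBSO)pentane-1,4-diol (2,3,5-tri-O-TBS-D-ribitol)
Conditions: LiBH4, THF, 0 °C → rt; then H2O
Reagents that add atoms: none
Why: Hydride reduction of the lactone through the lactol should give the open-chain 1,4-diol with all three stereocentres untouched, the low temperature keeping 1,2-silyl migration slow.

**Step 3**
Reactants: 4 tri-O-TBS ribitol
Product: 5 (2R,3S)-2,3,5-tris(TBSO)-4-oxopentanal
Conditions: (COCl)2, DMSO, CH2Cl2, −78 °C; Et3N, −78 → −30 °C; used crude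
Reagents that add atoms: none
Why: In a double Swern oxidation both hydroxyls are activated as alkoxysulfonium ions before base is added, so the 1,4-diol should go to the keto aldehyde without lactol or lactone formation, and the cold amine stage limits epimerisation of the two α-silyloxy centres.

**Step 4**
Reactants: 5 keto aldehyde; 6 ethane-1,2-diylbis(triphenylphosphonium) dibromide
Product: 8 (5S,6R)-5,6-bis(TBSO)-1-(TBSO-methyl)cyclohexa-1,3-diene, via Z-allylphosphonium bromide 7 (not isolated)
Conditions: 6 (1.1 equiv), KN(SiMe3)2 (1.1 equiv), THF, −78 °C; add 5, −78 °C → rt; then KN(SiMe3)2 (1.1 equiv), −78 °C → rt, 0.02 M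
Reagents that add atoms: ethane-1,2-diylbis(triphenylphosphonium) dibromide, [Br-].[Br-].C(C[P+](c1ccccc1)(c1ccccc1)c1ccccc1)[P+](c1ccccc1)(c1ccccc1)c1ccccc1
Why: Proposed new method: mono-deprotonation of 6 gives the β-phosphonio ylide Ph3P+CH2CH=PPh3 (its fragmentation to vinyltriphenylphosphonium and PPh3 is degenerate, because re-addition of PPh3 returns the same ylide and leaves no free base), which olefinates the aldehyde of 5 chemoselectively to the Z-allylic phosphonium salt 7 (new C4=C5); the second equivalent of base then makes the allylic ylide, whose α-carbon C6 closes onto the C1 ketone in an intramolecular Wittig reaction (new C1=C6) with loss of a second Ph3P=O. The closest known reaction types are bis-Wittig ring closures of dicarbonyl compounds with alkane-α,ω-diylbis(phosphoranes) and the cyclohexa-1,3-diene annulation in which an allylic phosphorane cyclises onto a ketone. The only ring closed is the carbocycle, by 6-exo-trig attack of C6 on the ketone carbon followed by oxaphosphetane collapse; attack through the γ-carbon would give a four-membered ring and is excluded. No stereocentre is created: C2 and C3 are carried through from the ribose diad. The step needs aldehyde-before-ketone chemoselectivity (secured by the reactivity gap and the staged base addition), a cis C4=C5 bond (secured by the Z-preference of the unstabilised ylide and, failing that, by E/Z equilibration of the delocalised allylic ylide, only the Z form of which can cyclise) and configurational integrity at the two α-silyloxy centres (secured by the non-chelating potassium counter-ion, low temperature and the absence of free base while the aldehyde is present). Two P=O bonds and closure of an unstrained six-membered ring drive the sequence.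

**Step 5**
Reactants: 8 tri-O-TBS diene
Product: 9 [(5S,6R)-5,6-bis(TBSO)cyclohexa-1,3-dien-1-yl]methanol
Conditions: HF·pyridine, pyridine, THF, 0 °C
Reagents that add atoms: none
Why: Buffered fluoride desilylation cleaves the unhindered primary allylic TBS ether much faster than the two secondary ones, which should unveil the allylic alcohol needed to direct the epoxidation without acid-induced aromatisation of the diene diol.

**Step 6**
Reactants: 9 dienyl carbinol; 10 tert-butyl hydroperoxide
Product: 11 [(1S,4S,5S,6S)-4,5-bis(TBSO)-7-oxabicyclo[4.1.0]hept-2-en-6-yl]methanol (oxirane trans to both silyloxy groups)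
Conditions: VO(acac)2 (5 mol %), t-BuOOH (1.5 equiv, decane), CH2Cl2, 0 °C
Reagents that add atoms: tert-butyl hydroperoxide, CC(C)(C)OO
Why: Hydroxyl-directed vanadium-catalysed epoxidation should oxidise only the allylic-alcohol alkene C1=C6 (not C4=C5) and deliver oxygen anti to the C2 silyloxy group, which allylic 1,2-strain with the C1 substituent forces pseudoaxial, and anti to the cis C3 silyloxy group, so that C1 and C6 are set together by substrate control.

**Step 7**
Reactants: 11 bis-O-TBS epoxy alcohol
Product: 12 (1S,4S,5S,6R)-6-(hydroxymethyl)-7-oxabicyclo[4.1.0]hept-2-ene-4,5-diol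
Conditions: Bu4NF, AcOH (1:1), THF, 0 °C → rt
Reagents that add atoms: none
Why: Fluoride-mediated cleavage of the two secondary silyl ethers under acetic acid buffering keeps the alkoxide concentration low, which should suppress Payne rearrangement and opening of the allylic epoxide.

**Step 8**
Reactants: 12 epoxy triol; 13 benzoyl chloride
Product: 14 [(1S,4S,5S,6R)-4-(benzoyloxy)-5-hydroxy-7-oxabicyclo[4.1.0]hept-2-en-6-yl]methyl benzoate (target)
Conditions: BzCl (2.1 equiv), pyridine, CH2Cl2, −30 → 0 °C
Reagents that add atoms: benzoyl chloride, O=C(Cl)c1ccccc1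
Why: Pyridine-mediated acylation follows steric accessibility, so the primary hydroxyl and then the allylic C3 hydroxyl should be esterified while the C2 hydroxyl, flanked by the fully substituted epoxide carbon, stays free.

**Compound list**
1 | D-ribono-1,4-lactone | O=C1[C@H](O)[C@H](O)[C@@H](CO)O1 | starting material
2 | tert-butyldimethylsilyl chloride | CC(C)(C)[Si](C)(C)Cl | starting material
3 | 2,3,5-tri-O-TBS-D-ribono-1,4-lactone | O=C1[C@H](O[Si](C)(C)C(C)(C)C)[C@H](O[Si](C)(C)C(C)(C)C)[C@@H](CO[Si](C)(C)C(C)(C)C)O1 | intermediate
4 | (2S,3R,4R)-2,3,5-tris(TBSO)pentane-1,4-diol | OC[C@H](O[Si](C)(C)C(C)(C)C)[C@H](O[Si](C)(C)C(C)(C)C)[C@H](O)CO[Si](C)(C)C(C)(C)C | intermediate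
5 | (2R,3S)-2,3,5-tris(TBSO)-4-oxopentanal | O=C[C@H](O[Si](C)(C)C(C)(C)C)[C@H](O[Si](C)(C)C(C)(C)C)C(=O)CO[Si](C)(C)C(C)(C)C | intermediate
6 | ethane-1,2-diylbis(triphenylphosphonium) dibromide | [Br-].[Br-].C(C[P+](c1ccccc1)(c1ccccc1)c1ccccc1)[P+](c1ccccc1)(c1ccccc1)c1ccccc1 | starting material
7 | Z-allylphosphonium bromide (first Wittig product, not isolated) | [Br-].c1ccccc1[P+](c1ccccc1)(c1ccccc1)C/C=C\[C@H](O[Si](C)(C)C(C)(C)C)[C@H](O[Si](C)(C)C(C)(C)C)C(=O)CO[Si](C)(C)C(C)(C)C | intermediate
8 | (5S,6R)-5,6-bis(TBSO)-1-(TBSO-methyl)cyclohexa-1,3-diene | CC(C)(C)[Si](C)(C)OCC1=CC=C[C@H](O[Si](C)(C)C(C)(C)C)[C@@H]1O[Si](C)(C)C(C)(C)C | intermediate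
9 | [(5S,6R)-5,6-bis(TBSO)cyclohexa-1,3-dien-1-yl]methanol | OCC1=CC=C[C@H](O[Si](C)(C)C(C)(C)C)[C@@H]1O[Si](C)(C)C(C)(C)C | intermediate
10 | tert-butyl hydroperoxide | CC(C)(C)OO | starting material
11 | [(1S,4S,5S,6S)-4,5-bis(TBSO)-7-oxabicyclo[4.1.0]hept-2-en-6-yl]methanol | OC[C@]12O[C@H]1C=C[C@H](O[Si](C)(C)C(C)(C)C)[C@@H]2O[Si](C)(C)C(C)(C)C | intermediate
12 | (1S,4S,5S,6R)-6-(hydroxymethyl)-7-oxabicyclo[4.1.0]hept-2-ene-4,5-diol | OC[C@]12O[C@H]1C=C[C@H](O)[C@@H]2O | intermediate
13 | benzoyl chloride | O=C(Cl)c1ccccc1 | starting material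
14 | [(1S,4S,5S,6R)-4-(benzoyloxy)-5-hydroxy-7-oxabicyclo[4.1.0]hept-2-en-6-yl]methyl benzoate | O=C(OC[C@]12O[C@H]1C=C[C@H](OC(=O)c1ccccc1)[C@@H]2O)c1ccccc1 | target

**Step count and risks**
Total steps: 8. Longest linear sequence: 8 (fully linear from 1).

Steps most likely to fail:

1. Step 4 (proposed new method). What may go wrong:
 - the amide base may add irreversibly to the vinylphosphonium fragment of the mono-ylide;
 - the allylic ylide may undergo vinylogous β-elimination of the C3 silyloxide instead of cyclising;
 - the keto aldehyde may enolise, epimerise or eliminate before it is olefinated.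

 Fallback with known chemistry, setting out from 5 and returning at 8: the aldehyde of 5 is methylenated chemoselectively with Ph3P=CH2 (THF, −78 °C) to (3S,4S)-1,3,4-tris(TBSO)hex-5-en-2-one F1. Allylmagnesium bromide CH2=CHCH2MgBr (THF, −78 °C) adds to the ketone to give the tertiary homoallylic alcohol F2, an epimer mixture at the carbinol carbon that does not matter because this centre becomes sp2. Ring-closing metathesis with the second-generation Grubbs catalyst (CH2Cl2, 40 °C) closes the cyclohexenol F3. Burgess dehydration towards the allylic ring methylene (benzene, 50 °C) should then give the conjugated diene 8.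

2. Step 6. What may go wrong: insufficient facial discrimination, because the directing CH2OH is exocyclic and can reach either face, or Lewis-acid-promoted opening of the allylic epoxide.

 Fallback, setting out from 9 and returning at 11: the source of stereocontrol is switched from the substrate to the catalyst by a Sharpless asymmetric epoxidation (Ti(OiPr)4, L-(+)-diethyl tartrate, t-BuOOH, 4 Å molecular sieves, CH2Cl2, −20 °C). The tartrate-defined face coincides with the sterically preferred one (matched case). This fallback makes no new compound (F0).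

3. Step 8. What may go wrong: incomplete discrimination between the C3 and C2 hydroxyls in the second acylation, or over-acylation to the tribenzoate.

 Fallback, setting out from 12 and returning at 14: the primary hydroxyl alone is benzoylated (BzCl 1.0 equiv, 2,4,6-collidine, CH2Cl2, −40 °C) to [(1S,4S,5S,6R)-4,5-dihydroxy-7-oxabicyclo[4.1.0]hept-2-en-6-yl]methyl benzoate F4. The cis-1,2-diol is then mono-benzoylated under tin-chelate control (Me2SnCl2 cat., BzCl, K2CO3, THF, rt), which activates the diol as a five-membered stannylene and should acylate the less hindered allylic oxygen to give 14.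

**Further compounds**
F1 | step 4 | (3S,4S)-1,3,4-tris(TBSO)hex-5-en-2-one | C=C[C@H](O[Si](C)(C)C(C)(C)C)[C@H](O[Si](C)(C)C(C)(C)C)C(=O)CO[Si](C)(C)C(C)(C)C
F2 | step 4 | (3S,4S)-3,4-bis(TBSO)-2-(TBSO-methyl)-2-allylhex-5-en-2-ol skeleton: tertiary homoallylic alcohol, epimer mixture at the carbinol carbon | C=C[C@H](O[Si](C)(C)C(C)(C)C)[C@H](O[Si](C)(C)C(C)(C)C)C(O)(CC=C)CO[Si](C)(C)C(C)(C)C
F3 | step 4 | (5S,6S)-5,6-bis(TBSO)-1-(TBSO-methyl)cyclohex-3-en-1-ol, epimer mixture at C1 | OC1(CO[Si](C)(C)C(C)(C)C)CC=C[C@H](O[Si](C)(C)C(C)(C)C)[C@@H]1O[Si](C)(C)C(C)(C)C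
F0 | step 6 | none | none
F4 | step 8 | [(1S,4S,5S,6R)-4,5-dihydroxy-7-oxabicyclo[4.1.0]hept-2-en-6-yl]methyl benzoate | O=C(OC[C@]12O[C@H]1C=C[C@H](O)[C@@H]2O)c1ccccc1
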